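- Counted in equivalents of substrate, each product spends its own nucleophile, so a run's first reading tells us roughly what is left of each, before target has sunk far.

all flasks: substrate 0.10 M; first nucleophile 1.05 equiv
- gamma: second nucleophile 2.5 equiv; run made earlier
- zeta: second nucleophile 3.8 equiv; run made earlier
- flask: second nucleophile 5.00 equiv; time 8.0 h

| run | time / h | target / % | other capture product / % |
|---|---|---|---|
| gamma | 0.500 | 56.3 | 28.7 |
| gamma | 0.833 | 55.6 | 29.7 |
| gamma | 1.33 | 54.9 | 29.1 |
| gamma | 2.00 | 52.8 | 30.6 |
| gamma | 3.00 | 54.1 | 29.9 |
| gamma | 4.00 | 50.6 | 31.1 |
| gamma | 6.00 | 50.7 | 29.8 |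
| zeta | 0.333 | 50.3 | 38.3 |
| zeta | 1.00 | 49.2 | 37.8 |
| zeta | 2.00 | 48.0 | 38.0 |
| zeta | 3.00 | 46.2 | 39.2 |
| zeta | 4.00 | 46.3 | 39.2 |
| zeta | 5.00 | 45.0 | 39.0 |
| zeta | 6.00 | 44.7 | 40.5 |

(each reading ± 1 percentage point)

* ratio of target to other capture product at 4.0 s
* ratio of target to other capture product at 8.0 h

- the numbers in the tables scatter by 1 percentage point (one standard deviation)
- a reading or a percentage of target counts all its forms, free or not

- We assume both nucleophiles compete for one thing, with target forming against other capture product as s × c(first nucleophile)/c(second nucleophile).
- Dividing rate by rate drops time, leaving for each nucleophile the logarithm of charge over remainder.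
- The first readings give 6.30 in the gamma run and 6.14 in the zeta run.
- Their mean, 6.22, is our reading of the selectivity factor, the first logarithm over the second.
- Second nucleophile: by hand, more of it lowers the starting ratio to s × charge of first over charge of second, which for the flask is 1.31, our figure for 4.0 s. In the runs, going from 2.5 equiv to 3.8 equiv moves first-reading target from 56.3% to 50.3%.
- Time: by hand, target should sink once capture ends. The gamma run loses target at a pace that scales to a factor 0.859 over 8.0 h. An even split of the substrate would need s of 6.14, close to ours, so we take parity for the end of capture and 0.859 as our ratio at 8.0 h.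
- The forecast says 1 and 0.83: “Ratio × equiv is about 4.9–5.1, so the partition goes as 1/[second nucleophile]”. Our early figure is higher.
- The flask gives 1.26 at 4.0 s and 0.887 at 8.0 h.

    crystals ⇌ target, rate k1*(cs1 - [target]) while solid is left; crystals form when [target] > cs1 (solubility = 0.0800 M, k = 37.0 /min)
    second nucleophile + intermediate → other capture product (k = 16.0 /M/min)
    target → over-reaction product (k = 2.84 × 10⁻⁴ /min)
    substrate → intermediate (k = 1.72 /min)
    intermediate → solvolysis product (k = 1.82 /min)
    first nucleophile + intermediate → target (k = 96.6 /M/min)

- At 0.4037 min in the flask, the step to target used intermediate 1.0 times as fast as the step to other capture product, while the ratio of the products themselves was 1.26 at 4.0 s. Half of the flask's turnover to target was done by 0.425 min, and half of that to other capture product by 0.493 min. The flask's remainders at 8.00 h, 57.1% of first nucleophile and 91.1% of second, give s of 6.01. For the neighbour with 12.0 equiv, our s gives 0.544, and that flask shows 0.524 at 4.0 s.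

Readings and results are simulated with constants of no real substance, noise included.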